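Enabling disconnections and ring order:

1. The acid comes from its methyl ester; the ester from a cyclobutene by syn addition of H and isopropenyl across the ring alkene (this sets both cyclobutane stereocentres, trans); the cyclobutene from the fragment union.
2. Key disconnection: the bond between the quaternary carbon C6 of the carbocycle (chromene numbering) and the exocyclic CH2, made by Pd-catalysed asymmetric allylic dearomatisation of a C6-prenylated phloroglucinol core with an achiral (cyclobutenyl)methyl carbonate.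
3. Enabling feature: C6 lies between the oxygen-bearing carbons C5 and C7 of the six-membered carbocycle (the 2-position of a cyclic 1,3-dicarbonyl; in the aromatic tautomer a ring carbon flanked by two phenolic oxygens), so it is a soft prochiral carbon nucleophile; and the CH2 is bonded to cyclobutane carbon C1, which can be carried as an sp2 carbon of a C1=C2 ring alkene, so the CH2 becomes an allylic terminus.
4. Core from 3,5-dimethoxyphenol: lactone ring first (iminium-catalysed Friedel–Crafts/hemiacetalisation sets the side-chain centre), acylation, lactone-to-dihydropyranone ring switch by methanolysis/oxa-Michael (the ring oxygen ends between the two carbon substituents), demethylation/relactonisation on the other oxygen, then iodination/Stille prenylation of the last ring carbon.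
5. Ring order: cyclobutene (enamine–acrylate [2+2], Hofmann elimination); lactone; dihydropyranone; carbocycle dearomatised in the key step; saturated cyclobutane with its two stereocentres last.

Key step: step 12

Assumption (remark on the chemistry): the ligand enantiomers named in steps 12 and 13 are those expected from the accepted working models; if either reaction shows the opposite sense of induction, the antipodal ligand is to be used.

Step 1
Reactants: 1 N,N,2-trimethylprop-1-en-1-amine; 2 methyl prop-2-enoate
Product: 3 methyl 2-(dimethylamino)-3,3-dimethylcyclobutane-1-carboxylate (racemic, cis/trans mixture)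
Conditions: MeCN, 80 °C, sealed vessel
Reagents that add atoms: none
Why: Thermal formal [2+2] cycloaddition of an enamine without hydrogen on its nucleophilic carbon to an acrylate (Michael addition, then Mannich ring closure) should bond the gem-dimethyl carbon to the acrylate CH2 and the ester-bearing carbon to the amino carbon; both stereocentres formed are removed in step 2.

Step 2
Reactants: 3 methyl 2-(dimethylamino)-3,3-dimethylcyclobutane-1-carboxylate
Product: 5 methyl 3,3-dimethylcyclobut-1-ene-1-carboxylate, via trimethylammonium iodide 4 (not isolated)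
Conditions: MeI, MeCN, 20 °C; then NaOMe, MeOH, 0 to 20 °C
Reagents that add atoms: none
Why: Exhaustive N-methylation followed by Hofmann-type E1cB elimination (loss of the proton alpha to the ester) should place the double bond between the ester-bearing carbon and the former amino carbon, giving the conjugated cyclobutene ester.

Step 3
Reactants: 5 methyl 3,3-dimethylcyclobut-1-ene-1-carboxylate
Product: 6 (3,3-dimethylcyclobut-1-en-1-yl)methanol
Conditions: i-Bu2AlH (2.2 equiv), CH2Cl2, −78 to 0 °C; aqueous sodium potassium tartrate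
Reagents that add atoms: none
Why: 1,2-Reduction of the conjugated ester with i-Bu2AlH at low temperature should give the allylic alcohol and leave the strained ring alkene untouched.

Step 4
Reactants: 6 (3,3-dimethylcyclobut-1-en-1-yl)methanol
Product: 7 (3,3-dimethylcyclobut-1-en-1-yl)methyl methyl carbonate
Conditions: ClCO2Me, pyridine, CH2Cl2, 0 °C
Reagents that add atoms: methyl chloroformate, COC(=O)Cl
Why: O-Acylation of the primary allylic alcohol gives the allylic methyl carbonate, the ionisable group needed for η3-allylpalladium formation in step 12.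

Step 5
Reactants: 8 3,5-dimethoxyphenol; 9 (2E)-hex-2-enal
Product: 10 (4R)-5,7-dimethoxy-4-propyl-3,4-dihydro-2H-chromen-2-ol (both C2 epimers)
Conditions: (S)-2-[diphenyl(trimethylsilyloxy)methyl]pyrrolidine (20 mol %), PhCO2H (20 mol %), toluene, 0 to 20 °C
Reagents that add atoms: none
Why: Iminium-catalysed Friedel–Crafts alkylation of the electron-rich phenol at the carbon ortho to OH followed by hemiacetalisation; the bulky silyloxydiphenylmethyl group of the (S)-catalyst shields one face of the E-iminium ion, so the arene should add to the other face of C3 of the enal and set the (R) benzylic centre.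

Step 6
Reactants: 10 (4R)-5,7-dimethoxy-4-propyl-3,4-dihydro-2H-chromen-2-ol
Product: 11 (4R)-5,7-dimethoxy-4-propyl-3,4-dihydro-2H-chromen-2-one
Conditions: Dess–Martin periodinane, CH2Cl2, 20 °C
Reagents that add atoms: none
Why: Dess–Martin oxidation of the lactol to the six-membered aryl lactone; the benzylic stereocentre is beta to the carbonyl and cannot epimerise.

Step 7
Reactants: 11 (4R)-5,7-dimethoxy-4-propyl-3,4-dihydro-2H-chromen-2-one; 12 3-methylbut-2-enoic acid
Product: 13 (4R)-5,7-dimethoxy-8-(3-methylbut-2-enoyl)-4-propyl-3,4-dihydro-2H-chromen-2-one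
Conditions: (CF3CO)2O, H3PO4 (85 %, cat.), CH2Cl2, 0 to 20 °C
Reagents that add atoms: none
Why: Friedel–Crafts acylation through the mixed trifluoroacetic anhydride should occur at C8 (para to the C5 methoxy, ortho to the C7 methoxy), because C6 sits between two methoxy groups and the methyl of the C5 methoxy is pushed towards C6 by the C4 substituent.

Step 8
Reactants: 13 (4R)-5,7-dimethoxy-8-(3-methylbut-2-enoyl)-4-propyl-3,4-dihydro-2H-chromen-2-one
Product: 15 methyl (3R)-3-(5,7-dimethoxy-2,2-dimethyl-4-oxo-3,4-dihydro-2H-chromen-8-yl)hexanoate, via ring-opened sodium phenolate 14 (not isolated)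
Conditions: NaOMe (0.3 equiv), MeOH, 20 °C; AcOH quench
Reagents that add atoms: methanol, CO
Why: Methoxide-catalysed methanolysis of the aryl lactone frees the only phenoxide of the molecule, which lies between the side chain and the enone and should close the dihydropyranone ring by 6-endo oxa-Michael addition (chromanone formation), so the ring oxygen is fixed between the two carbon substituents.

Step 9
Reactants: 15 methyl (3R)-3-(5,7-dimethoxy-2,2-dimethyl-4-oxo-3,4-dihydro-2H-chromen-8-yl)hexanoate
Product: 16 (10R)-5-hydroxy-2,2-dimethyl-10-propyl-2,3,9,10-tetrahydro-4H,8H-pyrano[2,3-f]chromene-4,8-dione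
Conditions: BBr3 (4 equiv), CH2Cl2, −78 to 0 °C; H2O; then TsOH (cat.), toluene, 80 °C
Reagents that add atoms: none
Why: Lewis-acid cleavage of both aryl methyl ethers, then lactonisation of the ester with the phenol next to the side chain (the only oxygen that can form the six-membered lactone), while the other phenol stays hydrogen-bonded to the ketone; the stereocentre is not touched.

Step 10
Reactants: 16 (10R)-5-hydroxy-2,2-dimethyl-10-propyl-2,3,9,10-tetrahydro-4H,8H-pyrano[2,3-f]chromene-4,8-dione
Product: 17 (10R)-5-hydroxy-6-iodo-2,2-dimethyl-10-propyl-2,3,9,10-tetrahydro-4H,8H-pyrano[2,3-f]chromene-4,8-dione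
Conditions: N-iodosuccinimide, TsOH (10 mol %), MeCN, 0 to 20 °C
Reagents that add atoms: N-iodosuccinimide, O=C1CCC(=O)N1I
Why: Electrophilic aromatic iodination can only occur at the single unsubstituted ring carbon, which is ortho to the free hydroxyl.

Step 11
Reactants: 17 (10R)-5-hydroxy-6-iodo-2,2-dimethyl-10-propyl-2,3,9,10-tetrahydro-4H,8H-pyrano[2,3-f]chromene-4,8-dione; 18 tributyl(3-methylbut-2-en-1-yl)stannane
Product: 19 (10R)-5-hydroxy-2,2-dimethyl-6-(3-methylbut-2-en-1-yl)-10-propyl-2,3,9,10-tetrahydro-4H,8H-pyrano[2,3-f]chromene-4,8-dione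
Conditions: Pd(PPh3)4 (5 mol %), DMF, 90 °C
Reagents that add atoms: none
Why: Stille cross-coupling of the aryl iodide with the prenylstannane, with transfer through the tin-bearing carbon, should give the linear prenyl arene at C6.

Step 12
Reactants: 19 (10R)-5-hydroxy-2,2-dimethyl-6-(3-methylbut-2-en-1-yl)-10-propyl-2,3,9,10-tetrahydro-4H,8H-pyrano[2,3-f]chromene-4,8-dione; 7 (3,3-dimethylcyclobut-1-en-1-yl)methyl methyl carbonate
Product: 21 methyl (3R)-3-[(6S)-6-[(3,3-dimethylcyclobut-1-en-1-yl)methyl]-5-hydroxy-2,2-dimethyl-6-(3-methylbut-2-en-1-yl)-4,7-dioxo-3,4,6,7-tetrahydro-2H-chromen-8-yl]hexanoate, via ring-opened disodium bis-phenolate 20 (not isolated)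
Conditions: NaOMe (2.1 equiv), MeOH/THF, 0 °C; then Pd2(dba)3·CHCl3 (2.5 mol %), N,N′-[(1R,2R)-cyclohexane-1,2-diyl]bis[2-(diphenylphosphanyl)benzamide] (7.5 mol %), −20 to 0 °C; aqueous HCl to pH 3
Reagents that add atoms: sodium methoxide, [Na+].[O-]C
Why: Zerovalent palladium ionises carbonate 7 to an η3-allyl complex whose termini are the exocyclic CH2 and ring carbon C2 of the cyclobutene, and the soft dianion 20 attacks the CH2 terminus through C6 from outside the coordination sphere (Tsuji–Trost allylic alkylation), which forms the C6–CH2 bond, makes C6 quaternary and turns the aromatic ring into the enolised cyclohexadienone. The closest known reaction type is the palladium-catalysed allylic dearomatisation of acylphloroglucinols and of 1,3-disubstituted 2-naphthols, the latter enantioselective with this class of C2-symmetric bis(phosphine) ligand. No ring is closed in this step. The new stereocentre C6 is controlled by the chiral ligand, whose pocket differentiates the diastereotopic faces of the planar nucleophile; the distant side-chain centre is not expected to interfere. C- over O-allylation is secured by the reversibility of O-allylation under palladium together with the stability of the β-triketone enolate formed on C-attack, C6 over C8 by the two oxido groups that flank only C6, and attack at the CH2 terminus by the gem-dimethyl group that screens the ring terminus of the allyl unit.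

Step 13
Reactants: 21 methyl (3R)-3-[(6S)-6-[(3,3-dimethylcyclobut-1-en-1-yl)methyl]-5-hydroxy-2,2-dimethyl-6-(3-methylbut-2-en-1-yl)-4,7-dioxo-3,4,6,7-tetrahydro-2H-chromen-8-yl]hexanoate; 22 2-bromoprop-1-ene
Product: 23 methyl (3R)-3-[(6R)-6-{[(1S,2R)-3,3-dimethyl-2-(prop-1-en-2-yl)cyclobutyl]methyl}-5-hydroxy-2,2-dimethyl-6-(3-methylbut-2-en-1-yl)-4,7-dioxo-3,4,6,7-tetrahydro-2H-chromen-8-yl]hexanoate
Conditions: Cu(OAc)2 (5 mol %), (R)-DTBM-SEGPHOS (6 mol %), Pd(OAc)2 (2 mol %), 2-dicyclohexylphosphino-2′,4′,6′-triisopropylbiphenyl (4 mol %), MeSiH(OMe)2 (3 equiv), LiOMe (3 equiv), THF, 40 °C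
Reagents that add atoms: none
Why: Proposed new method: a ligated copper hydride (monovalent copper) should add syn across the strained trisubstituted ring alkene, hydrogen going to the CH2-bearing carbon and copper to the less substituted carbon, as in the known copper hydride-catalysed hydroamination of 1-substituted cyclobutenes; the secondary cyclobutylcopper should transmetallate with retention to the isopropenylpalladium bromide formed from 22, and reductive elimination then places isopropenyl cis to the new C–H bond, that is trans to the CH2 substituent, with both ring stereocentres fixed by the chiral bisphosphine on copper in the hydrocupration; the closest known reaction type is the dual copper hydride/palladium hydroarylation and hydroalkenylation of styrenes and terminal alkenes, which has not been shown on a trisubstituted cyclobutene or next to a quaternary carbon.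

Step 14
Reactants: 23 methyl (3R)-3-[(6R)-6-{[(1S,2R)-3,3-dimethyl-2-(prop-1-en-2-yl)cyclobutyl]methyl}-5-hydroxy-2,2-dimethyl-6-(3-methylbut-2-en-1-yl)-4,7-dioxo-3,4,6,7-tetrahydro-2H-chromen-8-yl]hexanoate
Product: 24 (3R)-3-[(6R)-6-{[(1S,2R)-3,3-dimethyl-2-(prop-1-en-2-yl)cyclobutyl]methyl}-5-hydroxy-2,2-dimethyl-6-(3-methylbut-2-en-1-yl)-4,7-dioxo-3,4,6,7-tetrahydro-2H-chromen-8-yl]hexanoic acid (target)
Conditions: LiOH·H2O (5 equiv), THF/H2O, 0 to 20 °C; aqueous HCl to pH 3
Reagents that add atoms: lithium hydroxide, [Li+].[OH-]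
Why: Saponification of the methyl ester while the vinylogous acid is protected as its enolate; none of the four stereocentres is enolisable under these conditions (C6 carries no hydrogen, the side-chain centre is beta to the carboxylate).

Compound list

1 | N,N,2-trimethylprop-1-en-1-amine | CC(C)=CN(C)C | starting material
2 | methyl prop-2-enoate | C=CC(=O)OC | starting material
3 | methyl 2-(dimethylamino)-3,3-dimethylcyclobutane-1-carboxylate (racemic, cis/trans) | COC(=O)C1CC(C)(C)C1N(C)C | intermediate
4 | 2-(methoxycarbonyl)-N,N,N,4,4-pentamethylcyclobutan-1-aminium iodide | COC(=O)C1CC(C)(C)C1[N+](C)(C)C.[I-] | intermediate (not isolated)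
5 | methyl 3,3-dimethylcyclobut-1-ene-1-carboxylate | COC(=O)C1=CC(C)(C)C1 | intermediate
6 | (3,3-dimethylcyclobut-1-en-1-yl)methanol | OCC1=CC(C)(C)C1 | intermediate
7 | (3,3-dimethylcyclobut-1-en-1-yl)methyl methyl carbonate | COC(=O)OCC1=CC(C)(C)C1 | intermediate
8 | 3,5-dimethoxyphenol | COc1cc(O)cc(OC)c1 | starting material
9 | (2E)-hex-2-enal | CCC/C=C/C=O | starting material
10 | (4R)-5,7-dimethoxy-4-propyl-3,4-dihydro-2H-chromen-2-ol (C2 epimers) | CCC[C@@H]1CC(O)Oc2cc(OC)cc(OC)c12 | intermediate
11 | (4R)-5,7-dimethoxy-4-propyl-3,4-dihydro-2H-chromen-2-one | CCC[C@@H]1CC(=O)Oc2cc(OC)cc(OC)c12 | intermediate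
12 | 3-methylbut-2-enoic acid | CC(C)=CC(=O)O | starting material
13 | (4R)-5,7-dimethoxy-8-(3-methylbut-2-enoyl)-4-propyl-3,4-dihydro-2H-chromen-2-one | CCC[C@@H]1CC(=O)Oc2c(C(=O)C=C(C)C)c(OC)cc(OC)c12 | intermediate
14 | sodium 2-[(3R)-1-methoxy-1-oxohexan-3-yl]-3,5-dimethoxy-6-(3-methylbut-2-enoyl)phenolate | CCC[C@H](CC(=O)OC)c1c(OC)cc(OC)c(C(=O)C=C(C)C)c1[O-].[Na+] | intermediate (not isolated)
15 | methyl (3R)-3-(5,7-dimethoxy-2,2-dimethyl-4-oxo-3,4-dihydro-2H-chromen-8-yl)hexanoate | CCC[C@H](CC(=O)OC)c1c(OC)cc(OC)c2C(=O)CC(C)(C)Oc12 | intermediate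
16 | (10R)-5-hydroxy-2,2-dimethyl-10-propyl-2,3,9,10-tetrahydro-4H,8H-pyrano[2,3-f]chromene-4,8-dione | Oc1cc2OC(=O)C[C@@H](CCC)c2c2OC(C)(C)CC(=O)c12 | intermediate
17 | (10R)-5-hydroxy-6-iodo-2,2-dimethyl-10-propyl-2,3,9,10-tetrahydro-4H,8H-pyrano[2,3-f]chromene-4,8-dione | Oc1c(I)c2OC(=O)C[C@@H](CCC)c2c2OC(C)(C)CC(=O)c12 | intermediate
18 | tributyl(3-methylbut-2-en-1-yl)stannane | CCCC[Sn](CCCC)(CCCC)CC=C(C)C | starting material
19 | (10R)-5-hydroxy-2,2-dimethyl-6-(3-methylbut-2-en-1-yl)-10-propyl-2,3,9,10-tetrahydro-4H,8H-pyrano[2,3-f]chromene-4,8-dione | Oc1c(CC=C(C)C)c2OC(=O)C[C@@H](CCC)c2c2OC(C)(C)CC(=O)c12 | intermediate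
20 | disodium 5,7-bis-phenolate of methyl (3R)-3-[5,7-dihydroxy-2,2-dimethyl-6-(3-methylbut-2-en-1-yl)-4-oxo-3,4-dihydro-2H-chromen-8-yl]hexanoate | CCC[C@H](CC(=O)OC)c1c([O-])c(CC=C(C)C)c([O-])c2C(=O)CC(C)(C)Oc12.[Na+].[Na+] | intermediate (not isolated)
21 | methyl (3R)-3-[(6S)-6-[(3,3-dimethylcyclobut-1-en-1-yl)methyl]-5-hydroxy-2,2-dimethyl-6-(3-methylbut-2-en-1-yl)-4,7-dioxo-3,4,6,7-tetrahydro-2H-chromen-8-yl]hexanoate | CC1(C)C=C(C[C@]2(CC=C(C)C)C(=O)C([C@H](CCC)CC(=O)OC)=C3OC(C)(C)CC(=O)C3=C2O)C1 | intermediate
22 | 2-bromoprop-1-ene | CC(Br)=C | starting material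
23 | methyl (3R)-3-[(6R)-6-{[(1S,2R)-3,3-dimethyl-2-(prop-1-en-2-yl)cyclobutyl]methyl}-5-hydroxy-2,2-dimethyl-6-(3-methylbut-2-en-1-yl)-4,7-dioxo-3,4,6,7-tetrahydro-2H-chromen-8-yl]hexanoate | C=C(C)[C@H]1[C@H](C[C@]2(CC=C(C)C)C(=O)C([C@H](CCC)CC(=O)OC)=C3OC(C)(C)CC(=O)C3=C2O)CC1(C)C | intermediate
24 | (3R)-3-[(6R)-6-{[(1S,2R)-3,3-dimethyl-2-(prop-1-en-2-yl)cyclobutyl]methyl}-5-hydroxy-2,2-dimethyl-6-(3-methylbut-2-en-1-yl)-4,7-dioxo-3,4,6,7-tetrahydro-2H-chromen-8-yl]hexanoic acid | C=C(C)[C@H]1[C@H](C[C@]2(CC=C(C)C)C(=O)C([C@H](CCC)CC(=O)O)=C3OC(C)(C)CC(=O)C3=C2O)CC1(C)C | target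

Total step count: 14. Longest linear sequence: 10 steps (steps 5 to 14, from 3,5-dimethoxyphenol); the cyclobutene fragment takes 4 steps (steps 1 to 4).

Steps most likely to fail

Step 13 (Proposed new method). Hydrocupration may not take place at the ring carbon next to the gem-dimethyl group, or protonation of the alkylcopper (plain reduction of the ring alkene) may outrun transmetallation to palladium. The fallback uses known chemistry, sets out from 5 and 17, and comes back at 23; the cyclobutane stereocentres are set before the fragments are joined.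
- Rhodium-catalysed asymmetric 1,4-addition of potassium isopropenyltrifluoroborate to cyclobutene ester 5 ([Rh(cod)OH]2, (S)-BINAP, dioxane/H2O, 60 °C), then NaOMe equilibration, should give the trans ester methyl (1R,2R)-3,3-dimethyl-2-(prop-1-en-2-yl)cyclobutane-1-carboxylate F1. The beta carbon is set by the ligand and the alpha carbon by thermodynamic epimerisation.
- LiAlH4 in Et2O should give [(1R,2R)-3,3-dimethyl-2-(prop-1-en-2-yl)cyclobutyl]methanol F2.
- I2, PPh3 and imidazole should give (1R,2R)-1-(iodomethyl)-3,3-dimethyl-2-(prop-1-en-2-yl)cyclobutane F3.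
- Iodine–lithium exchange with t-BuLi at −78 °C and trapping with 9-methoxy-9-borabicyclo[3.3.1]nonane should give lithium 9-{[(1R,2R)-3,3-dimethyl-2-(prop-1-en-2-yl)cyclobutyl]methyl}-9-methoxy-9-borabicyclo[3.3.1]nonan-9-uide F4. The exocyclic carbon stays a carbanion equivalent, so the ring cannot open.
- B-alkyl Suzuki–Miyaura coupling of F4 with aryl iodide 17 (PdCl2(dppf), K3PO4, DMF, 60 °C) should give (10R)-6-{[(1S,2R)-3,3-dimethyl-2-(prop-1-en-2-yl)cyclobutyl]methyl}-5-hydroxy-2,2-dimethyl-10-propyl-2,3,9,10-tetrahydro-4H,8H-pyrano[2,3-f]chromene-4,8-dione F5.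
- Lactone methanolysis with NaOMe and palladium-catalysed asymmetric dearomative prenylation with 3-methylbut-2-en-1-yl methyl carbonate, under the type of catalyst system used in step 12 (handedness of the ligand chosen here for the drawn configuration at C6), should then deliver 23.

Step 12. Diastereofacial discrimination of the planar dianion may be poor with the hindered cyclobutenylmethyl allyl unit, or allyl methyl ether formation may compete in the methanolic medium. The fallback sets out from 16 and 7 and comes back at 21; it reverses the order in which the two groups are put on C6.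
- Ring-opened 16 (NaOMe, MeOH/THF) is C-allylated at its only free ring carbon with 7 and achiral Pd(PPh3)4, and acidic work-up closes the lactone again, giving (10R)-6-[(3,3-dimethylcyclobut-1-en-1-yl)methyl]-5-hydroxy-2,2-dimethyl-10-propyl-2,3,9,10-tetrahydro-4H,8H-pyrano[2,3-f]chromene-4,8-dione F6.
- The stereocentre is then set in a dearomative prenylation (NaOMe; Pd2(dba)3·CHCl3, the bis(phosphine) ligand of step 12 or its enantiomer, 3-methylbut-2-en-1-yl methyl carbonate), which gives 21. Prenyl is the allyl partner for which ligand control in this reaction type is best documented.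

Step 11. Allylic transposition during tin-to-palladium transfer may give the 1,1-dimethylallyl isomer, or the hindered ortho-iodophenol may undergo protodeiodination. The fallback sets out from 16 and comes back at 19.
- O-Alkylation of the phenol with 3-chloro-3-methylbut-1-yne (DBU, CuCl2 cat., MeCN, 0 °C) should give (10R)-2,2-dimethyl-5-[(2-methylbut-3-yn-2-yl)oxy]-10-propyl-2,3,9,10-tetrahydro-4H,8H-pyrano[2,3-f]chromene-4,8-dione F7.
- Semihydrogenation (H2, Pd/CaCO3 poisoned with Pb(OAc)2, quinoline, EtOAc) should give (10R)-2,2-dimethyl-5-[(2-methylbut-3-en-2-yl)oxy]-10-propyl-2,3,9,10-tetrahydro-4H,8H-pyrano[2,3-f]chromene-4,8-dione F8.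
- Aromatic Claisen rearrangement in toluene at 110 °C should move the allyl unit, with inversion of its ends, to the only free ortho carbon and give 19.

Further compounds

F1 | step 13 | methyl (1R,2R)-3,3-dimethyl-2-(prop-1-en-2-yl)cyclobutane-1-carboxylate | C=C(C)[C@H]1[C@H](C(=O)OC)CC1(C)C
F2 | step 13 | [(1R,2R)-3,3-dimethyl-2-(prop-1-en-2-yl)cyclobutyl]methanol | C=C(C)[C@H]1[C@H](CO)CC1(C)C
F3 | step 13 | (1R,2R)-1-(iodomethyl)-3,3-dimethyl-2-(prop-1-en-2-yl)cyclobutane | C=C(C)[C@H]1[C@H](CI)CC1(C)C
F4 | step 13 | lithium 9-{[(1R,2R)-3,3-dimethyl-2-(prop-1-en-2-yl)cyclobutyl]methyl}-9-methoxy-9-borabicyclo[3.3.1]nonan-9-uide | C=C(C)[C@H]1[C@H](C[B-]2(OC)C3CCCC2CCC3)CC1(C)C.[Li+]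
F5 | step 13 | (10R)-6-{[(1S,2R)-3,3-dimethyl-2-(prop-1-en-2-yl)cyclobutyl]methyl}-5-hydroxy-2,2-dimethyl-10-propyl-2,3,9,10-tetrahydro-4H,8H-pyrano[2,3-f]chromene-4,8-dione | C=C(C)[C@H]1[C@H](Cc2c(O)c3C(=O)CC(C)(C)Oc3c3c2OC(=O)C[C@H]3CCC)CC1(C)C
F6 | step 12 | (10R)-6-[(3,3-dimethylcyclobut-1-en-1-yl)methyl]-5-hydroxy-2,2-dimethyl-10-propyl-2,3,9,10-tetrahydro-4H,8H-pyrano[2,3-f]chromene-4,8-dione | CC1(C)C=C(Cc2c(O)c3C(=O)CC(C)(C)Oc3c3c2OC(=O)C[C@H]3CCC)C1
F7 | step 11 | (10R)-2,2-dimethyl-5-[(2-methylbut-3-yn-2-yl)oxy]-10-propyl-2,3,9,10-tetrahydro-4H,8H-pyrano[2,3-f]chromene-4,8-dione | C#CC(C)(C)Oc1cc2OC(=O)C[C@@H](CCC)c2c2OC(C)(C)CC(=O)c12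
F8 | step 11 | (10R)-2,2-dimethyl-5-[(2-methylbut-3-en-2-yl)oxy]-10-propyl-2,3,9,10-tetrahydro-4H,8H-pyrano[2,3-f]chromene-4,8-dione | C=CC(C)(C)Oc1cc2OC(=O)C[C@@H](CCC)c2c2OC(C)(C)CC(=O)c12
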